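## Retrosynthetic overview

1. Azulene numbering is used for the bicycle: cyclopentane C1–C3, ring-fusion carbons C3a (quaternary, CH3) and C8a (H), cycloheptane C4–C8 (C5 ketone, C6–C7 oxirane). The target is traced back (acetylation, desilylation, oxidation, hydroxyl-directed epoxidation, 1,2-reduction) to a trans-fused C6=C7 enone.
2. Key disconnection C4–C5: the seven-membered ring is closed by a nickel-catalysed reductive coupling of the CH2Br group on C3a with a (Z)-2-methylbut-2-enoyl S-2-pyridyl thioester hanging on C8a. This delivers the ring, the ketone and the enone in one operation.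
3. Enabling feature: C4 is a neopentyl CH2 on quaternary C3a (inert to SN2, no β-hydrogen, but a good radical and alkylnickel partner). C4 and C8 are trans on the cyclopentane, so the seven-ring closure is unstrained while the competing 5-exo radical closure would need a trans-fused bicyclo[3.3.0]octane.
4. Side chain: Felkin–Anh addition of an enantiopure organocerium fragment (from ethyl acetate and methacrolein, Sharpless kinetic resolution) to a cis-acetylcyclopentane.
5. Cyclopentane: ring contraction (ozonolysis, aldol condensation, hydrogenation) of a catalytic asymmetric Diels–Alder adduct of isoprene and an (E)-2-methyl enal. Ring order: temporary cyclohexene, cyclopentane, cycloheptenone, oxirane.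

Key step: step 19

Assumption: the (R)-configured oxazaborolidinium catalyst of step 7 is taken to give the (1S,6R) adduct 13; if the sense of induction is the opposite, the equally available (S)-catalyst is used and nothing else changes.

## Route

Step 1
Reactants: 1 ethyl acetate; 2 methacrolein (2-methylprop-2-enal)
Product: 4 ethyl 3-hydroxy-4-methylpent-4-enoate (racemic), via lithium enolate 3 (not isolated)
Conditions: LiN(i-Pr)2, THF, −78 °C; then 2, −78 °C; aq. NH4Cl
Reagents that add atoms: none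
Why: Directed aldol addition of the preformed lithium ester enolate should occur 1,2 on the enal at −78 °C; the carbinol centre forms racemic and is resolved in step 2.

Step 2
Reactants: 4 ethyl 3-hydroxy-4-methylpent-4-enoate (racemic)
Product: 5 ethyl (3S)-3-hydroxy-4-methylpent-4-enoate
Conditions: Ti(Oi-Pr)4 (10 mol %), D-(−)-diisopropyl tartrate (12 mol %), t-BuOOH (0.6 equiv), 4 Å molecular sieves, CH2Cl2, −20 °C
Reagents that add atoms: none
Why: Sharpless kinetic resolution of a secondary allylic alcohol: with the D-(−)-tartrate the (3R)-enantiomer should be epoxidised much faster, so (3S)-5 is recovered and the side-chain carbinol centre is fixed by the catalyst.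

Step 3
Reactants: 5 ethyl (3S)-3-hydroxy-4-methylpent-4-enoate
Product: 6 ethyl (3S)-3-[(tert-butyldimethylsilyl)oxy]-4-methylpent-4-enoate
Conditions: TBSCl, imidazole, DMF, 23 °C
Reagents that add atoms: tert-butyldimethylsilyl chloride, C[Si](C)(Cl)C(C)(C)C
Why: Standard silylation of a secondary alcohol; the stereocentre is not touched.

Step 4
Reactants: 6 ethyl (3S)-3-[(tert-butyldimethylsilyl)oxy]-4-methylpent-4-enoate
Product: 7 (3S)-3-[(tert-butyldimethylsilyl)oxy]-4-methylpent-4-en-1-ol
Conditions: i-Bu2AlH (2.5 equiv), CH2Cl2, −78 → 0 °C; Rochelle salt work-up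
Reagents that add atoms: none
Why: Hydride reduction of the ester to the primary alcohol should leave the silyl ether and the alkene intact.

Step 5
Reactants: 7 (3S)-3-[(tert-butyldimethylsilyl)oxy]-4-methylpent-4-en-1-ol
Product: 8 tert-butyl{[(3S)-5-iodo-2-methylpent-1-en-3-yl]oxy}dimethylsilane
Conditions: I2, PPh3, imidazole, CH2Cl2, 0 → 23 °C
Reagents that add atoms: iodine, II
Why: Appel-type iodination of an unhindered primary alcohol through the alkoxyphosphonium salt; the stereocentre is remote from the reacting carbon.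

Step 6
Reactants: 9 3-[(tert-butyldimethylsilyl)oxy]propanal; 10 2-(triphenylphosphoranylidene)propanal
Product: 11 (2E)-5-[(tert-butyldimethylsilyl)oxy]-2-methylpent-2-enal
Conditions: toluene, 80 °C
Reagents that add atoms: none
Why: Wittig olefination with a stabilised formyl ylide should give the (E)-trisubstituted enal, which fixes the later cis relation of the quaternary methyl and the C8 chain.

Step 7
Reactants: 11 (2E)-5-[(tert-butyldimethylsilyl)oxy]-2-methylpent-2-enal; 12 isoprene
Product: 13 (1S,6R)-6-{2-[(tert-butyldimethylsilyl)oxy]ethyl}-1,4-dimethylcyclohex-3-ene-1-carbaldehyde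
Conditions: (R)-1-(2-methylphenyl)-3,3-diphenyltetrahydro-1H,3H-pyrrolo[1,2-c][1,3,2]oxazaborole (20 mol %) activated with Tf2NH (18 mol %), 12 (5 equiv), CH2Cl2, −40 → −20 °C
Reagents that add atoms: none
Why: Catalytic asymmetric Diels–Alder reaction of an α-substituted enal under chiral oxazaborolidinium activation: the "para" orientation puts the diene methyl 1,4 to the quaternary carbon, suprafacial addition to the (E)-enal places the formyl group trans to the silyloxyethyl chain (methyl cis to it), and the catalyst face selection should set both centres as (1S,6R).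

Step 8
Reactants: 13 (1S,6R)-6-{2-[(tert-butyldimethylsilyl)oxy]ethyl}-1,4-dimethylcyclohex-3-ene-1-carbaldehyde
Product: 14 [(1S,6R)-6-{2-[(tert-butyldimethylsilyl)oxy]ethyl}-1,4-dimethylcyclohex-3-en-1-yl]methanol
Conditions: NaBH4, MeOH, 0 °C
Reagents that add atoms: none
Why: Borohydride reduction of the non-enolisable aldehyde gives the neopentyl alcohol without touching a stereocentre.

Step 9
Reactants: 14 [(1S,6R)-6-{2-[(tert-butyldimethylsilyl)oxy]ethyl}-1,4-dimethylcyclohex-3-en-1-yl]methanol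
Product: 16 tert-butyl{2-[(1R,6S)-6-(bromomethyl)-3,6-dimethylcyclohex-3-en-1-yl]ethoxy}dimethylsilane, via triflate 15 (not isolated)
Conditions: Tf2O, 2,6-lutidine, CH2Cl2, −40 → 0 °C; then Bu4NBr, 0 → 40 °C
Reagents that add atoms: tetrabutylammonium bromide, CCCC[N+](CCCC)(CCCC)CCCC.[Br-]
Why: SN2 displacement of a neopentyl triflate by bromide: the triflate leaving group should compensate for the neopentyl retardation, and the aprotic medium with a strong nucleophile should suppress ionisation and 1,2-shift.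

Step 10
Reactants: 16 tert-butyl{2-[(1R,6S)-6-(bromomethyl)-3,6-dimethylcyclohex-3-en-1-yl]ethoxy}dimethylsilane
Product: 18 (3S,4S)-3-(bromomethyl)-4-{2-[(tert-butyldimethylsilyl)oxy]ethyl}-3-methyl-6-oxoheptanal, via ozonide 17 (not isolated)
Conditions: O3, CH2Cl2, −78 °C; then Me2S, −78 → 23 °C
Reagents that add atoms: ozone, O=[O+][O-]
Why: Ozonolysis with reductive work-up cleaves the only alkene to a methyl ketone and an aldehyde; primary alkyl bromides and silyl ethers tolerate these conditions and both stereocentres are spectators.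

Step 11
Reactants: 18 (3S,4S)-3-(bromomethyl)-4-{2-[(tert-butyldimethylsilyl)oxy]ethyl}-3-methyl-6-oxoheptanal
Product: 20 1-[(4S,5S)-4-(bromomethyl)-5-{2-[(tert-butyldimethylsilyl)oxy]ethyl}-4-methylcyclopent-1-en-1-yl]ethan-1-one, via aldol adduct 19 (not isolated)
Conditions: KOH (0.5 M aq.), THF, 23 °C
Reagents that add atoms: none
Why: Base-mediated intramolecular aldol condensation: the ketone enolate on the internal CH2 should attack the aldehyde to close the five-membered ring and dehydrate to the 1-acetylcyclopentene; enolisation of the aldehyde is hindered by the adjacent quaternary carbon, and the neopentyl bromide cannot eliminate or be displaced.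

Step 12
Reactants: 20 1-[(4S,5S)-4-(bromomethyl)-5-{2-[(tert-butyldimethylsilyl)oxy]ethyl}-4-methylcyclopent-1-en-1-yl]ethan-1-one
Product: 21 1-[(1S,2S,3S)-3-(bromomethyl)-2-{2-[(tert-butyldimethylsilyl)oxy]ethyl}-3-methylcyclopentyl]ethan-1-one
Conditions: H2 (1 atm), Pd/C (10 %), EtOAc, 23 °C
Reagents that add atoms: none
Why: Heterogeneous hydrogenation adds H2 syn to the alkene face opposite the adjacent silyloxyethyl chain, which should set C1 (azulene numbering) with the acetyl group cis to that chain; the neopentyl C–Br bond and the silyl ether should survive neutral conditions.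

Step 13
Reactants: 21 1-[(1S,2S,3S)-3-(bromomethyl)-2-{2-[(tert-butyldimethylsilyl)oxy]ethyl}-3-methylcyclopentyl]ethan-1-one
Product: 22 1-[(1S,2S,3S)-3-(bromomethyl)-2-(2-hydroxyethyl)-3-methylcyclopentyl]ethan-1-one
Conditions: HF·pyridine, pyridine, THF, 0 → 23 °C
Reagents that add atoms: none
Why: Buffered fluoride desilylation of the only silyl ether is mild enough not to epimerise the cis-acetyl centre.

Step 14
Reactants: 22 1-[(1S,2S,3S)-3-(bromomethyl)-2-(2-hydroxyethyl)-3-methylcyclopentyl]ethan-1-one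
Product: 23 2-[(1S,2S,5S)-2-acetyl-5-(bromomethyl)-5-methylcyclopentyl]acetaldehyde
Conditions: Dess–Martin periodinane, NaHCO3, CH2Cl2, 0 °C
Reagents that add atoms: none
Why: Dess–Martin oxidation of the primary alcohol under buffered, non-basic conditions should give the aldehyde without aldol reaction or epimerisation; the product is used at once.

Step 15
Reactants: 23 2-[(1S,2S,5S)-2-acetyl-5-(bromomethyl)-5-methylcyclopentyl]acetaldehyde; 24 methyl 2-[bis(2,2,2-trifluoroethoxy)phosphoryl]propanoate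
Product: 26 methyl (2Z)-4-[(1S,2S,5S)-2-acetyl-5-(bromomethyl)-5-methylcyclopentyl]-2-methylbut-2-enoate, via potassium phosphonate carbanion 25 (not isolated)
Conditions: 24, KN(SiMe3)2, 18-crown-6, THF, −78 °C; then 23, −78 °C
Reagents that add atoms: none
Why: Still–Gennari olefination: the electron-poor phosphonate should give the (Z)-2-methyl enoate under kinetic control, and the preformed, weakly basic carbanion should react with the aldehyde far faster than with the methyl ketone and should not enolise it.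

Step 16
Reactants: 8 tert-butyl{[(3S)-5-iodo-2-methylpent-1-en-3-yl]oxy}dimethylsilane; 26 methyl (2Z)-4-[(1S,2S,5S)-2-acetyl-5-(bromomethyl)-5-methylcyclopentyl]-2-methylbut-2-enoate
Product: 29 methyl (2Z)-4-[(1S,2S,5S)-5-(bromomethyl)-2-{(2S,5S)-5-[(tert-butyldimethylsilyl)oxy]-2-hydroxy-6-methylhept-6-en-2-yl}-5-methylcyclopentyl]-2-methylbut-2-enoate, via organolithium 27 (not isolated), via organocerium 28 (not isolated)
Conditions: 8, t-BuLi (2 equiv per 8), Et2O, −78 °C; anhydrous CeCl3, THF, −78 °C; then 26, −78 °C; aq. NH4Cl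
Reagents that add atoms: none
Why: Organocerium 1,2-addition to a ketone (iodine–lithium exchange, then transmetalation): the weakly basic reagent should add to the methyl ketone without enolisation or attack on the ester or the neopentyl bromide, and Felkin–Anh attack anti to the branched ring carbon C8a past the C1 hydrogen should set the tertiary carbinol as (2S); adducts arising from any minor enantiomer of the core are diastereomers and are removed here.

Step 17
Reactants: 29 methyl (2Z)-4-[(1S,2S,5S)-5-(bromomethyl)-2-{(2S,5S)-5-[(tert-butyldimethylsilyl)oxy]-2-hydroxy-6-methylhept-6-en-2-yl}-5-methylcyclopentyl]-2-methylbut-2-enoate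
Product: 30 (2Z)-4-[(1S,2S,5S)-5-(bromomethyl)-2-{(2S,5S)-5-[(tert-butyldimethylsilyl)oxy]-2-hydroxy-6-methylhept-6-en-2-yl}-5-methylcyclopentyl]-2-methylbut-2-enoic acid
Conditions: LiOH, THF/MeOH/H2O, 23 → 40 °C; then 1 M HCl to pH 3
Reagents that add atoms: lithium hydroxide, [Li+].[OH-]
Why: Saponification of the methyl ester; the carboxylate formed is no Michael acceptor, which should protect the Z-alkene from addition of the tertiary alkoxide, and the neopentyl bromide is inert to hydroxide.

Step 18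
Reactants: 30 (2Z)-4-[(1S,2S,5S)-5-(bromomethyl)-2-{(2S,5S)-5-[(tert-butyldimethylsilyl)oxy]-2-hydroxy-6-methylhept-6-en-2-yl}-5-methylcyclopentyl]-2-methylbut-2-enoic acid
Product: 31 S-pyridin-2-yl (2Z)-4-[(1S,2S,5S)-5-(bromomethyl)-2-{(2S,5S)-5-[(tert-butyldimethylsilyl)oxy]-2-hydroxy-6-methylhept-6-en-2-yl}-5-methylcyclopentyl]-2-methylbut-2-enethioate
Conditions: 2,2'-dipyridyl disulfide, PPh3, CH2Cl2, 23 °C
Reagents that add atoms: 2,2'-dipyridyl disulfide, c1ccc(SSc2ccccn2)nc1
Why: Redox condensation of the acid with the disulfide and phosphine gives the activated thioester under neutral conditions; the hindered tertiary alcohol should not be acylated at room temperature.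

Step 19
Reactants: 31 S-pyridin-2-yl (2Z)-4-[(1S,2S,5S)-5-(bromomethyl)-2-{(2S,5S)-5-[(tert-butyldimethylsilyl)oxy]-2-hydroxy-6-methylhept-6-en-2-yl}-5-methylcyclopentyl]-2-methylbut-2-enethioate
Product: 32 (1S,3aR,8aS)-1-{(2S,5S)-5-[(tert-butyldimethylsilyl)oxy]-2-hydroxy-6-methylhept-6-en-2-yl}-3a,6-dimethyl-2,3,3a,4,8,8a-hexahydroazulen-5(1H)-one
Conditions: NiBr2(dme) (20 mol %; dme = 1,2-dimethoxyethane), 4,4'-di-tert-butyl-2,2'-bipyridine (24 mol %), Zn powder (4 equiv), N,N-dimethylacetamide, 40 °C, 31 added over 12 h to a final 0.005 M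
Reagents that add atoms: none
Why: Proposed new method: this is the intramolecular version, on an α,β-unsaturated acyl donor, of the known intermolecular nickel-catalysed reductive ketone synthesis from primary alkyl halides and S-2-pyridyl thioesters, which is its closest known reaction type. Zerovalent nickel should insert into the chelating C(acyl)–S bond of 31 to give an acylnickel thiolate (divalent nickel), a monovalent nickel species should abstract bromine from the CH2Br group, and the neopentyl radical should be captured by the tethered acylnickel to give a trivalent acyl(alkyl)nickel that forms the C4–C5 bond by reductive elimination, Zn returning nickel to the low-valent state. The only ring closed is the seven-membered carbocycle, by C(sp3)–C(acyl) reductive elimination from an eight-membered nickelacycle (formally a 7-exo-trig acyl substitution). No stereocentre is created: the trans ring fusion (C3a, C8a) and the Z geometry of C6=C7 are carried in from 31. The step needs ring closure to win over oligomerisation, over 5-exo addition of the radical to C7 and over β-hydride loss; slow addition at high dilution, the trans disposition of C4 and C8 (5-exo closure would give a trans-fused bicyclo[3.3.0]octane) and the quaternary C3a (no β-hydrogen) should secure this.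

Step 20
Reactants: 32 (1S,3aR,8aS)-1-{(2S,5S)-5-[(tert-butyldimethylsilyl)oxy]-2-hydroxy-6-methylhept-6-en-2-yl}-3a,6-dimethyl-2,3,3a,4,8,8a-hexahydroazulen-5(1H)-one
Product: 33 (1S,3aR,5R,8aS)-1-{(2S,5S)-5-[(tert-butyldimethylsilyl)oxy]-2-hydroxy-6-methylhept-6-en-2-yl}-3a,6-dimethyl-1,2,3,3a,4,5,8,8a-octahydroazulen-5-ol
Conditions: NaBH4, CeCl3·7H2O, MeOH, −78 → −40 °C
Reagents that add atoms: none
Why: Luche reduction: 1,2-hydride delivery to the enone from the face opposite the axial 3a-methyl group (1,3 to C5) should give the (5R)-allylic alcohol with the hydroxyl cis to that methyl.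

Step 21
Reactants: 33 (1S,3aR,5R,8aS)-1-{(2S,5S)-5-[(tert-butyldimethylsilyl)oxy]-2-hydroxy-6-methylhept-6-en-2-yl}-3a,6-dimethyl-1,2,3,3a,4,5,8,8a-octahydroazulen-5-ol
Product: 34 (1S,3aR,5R,6R,7S,8aS)-1-{(2S,5S)-5-[(tert-butyldimethylsilyl)oxy]-2-hydroxy-6-methylhept-6-en-2-yl}-6,7-epoxy-3a,6-dimethyldecahydroazulen-5-ol
Conditions: VO(acac)2 (5 mol %), t-BuOOH (1.5 equiv), CH2Cl2, 0 → 23 °C
Reagents that add atoms: tert-butyl hydroperoxide, CC(C)(C)OO
Why: Hydroxyl-directed vanadium-catalysed epoxidation: the allylic C5 hydroxyl (and the side-chain tertiary hydroxyl on the same face) should deliver the oxygen syn, which places the oxirane on the face of the 3a-methyl group and sets C6 and C7; the isopropenyl group next to a silyl ether has no directing hydroxyl and should stay intact.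

Step 22
Reactants: 34 (1S,3aR,5R,6R,7S,8aS)-1-{(2S,5S)-5-[(tert-butyldimethylsilyl)oxy]-2-hydroxy-6-methylhept-6-en-2-yl}-6,7-epoxy-3a,6-dimethyldecahydroazulen-5-ol
Product: 35 (1S,3aR,6S,7S,8aS)-1-{(2S,5S)-5-[(tert-butyldimethylsilyl)oxy]-2-hydroxy-6-methylhept-6-en-2-yl}-6,7-epoxy-3a,6-dimethyloctahydroazulen-5(1H)-one
Conditions: Dess–Martin periodinane, NaHCO3, CH2Cl2, 0 → 23 °C
Reagents that add atoms: none
Why: Dess–Martin oxidation of the secondary epoxy alcohol gives the α,β-epoxy ketone under neutral conditions; the tertiary alcohol cannot be oxidised and the oxirane centres are untouched.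

Step 23
Reactants: 35 (1S,3aR,6S,7S,8aS)-1-{(2S,5S)-5-[(tert-butyldimethylsilyl)oxy]-2-hydroxy-6-methylhept-6-en-2-yl}-6,7-epoxy-3a,6-dimethyloctahydroazulen-5(1H)-one
Product: 36 (1S,3aR,6S,7S,8aS)-1-[(2S,5S)-2,5-dihydroxy-6-methylhept-6-en-2-yl]-6,7-epoxy-3a,6-dimethyloctahydroazulen-5(1H)-one
Conditions: HF·pyridine, pyridine, THF, 0 → 23 °C
Reagents that add atoms: none
Why: Buffered fluoride cleavage of the secondary allylic silyl ether should spare the epoxy ketone, which strongly basic fluoride sources could enolise or open.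

Step 24
Reactants: 36 (1S,3aR,6S,7S,8aS)-1-[(2S,5S)-2,5-dihydroxy-6-methylhept-6-en-2-yl]-6,7-epoxy-3a,6-dimethyloctahydroazulen-5(1H)-one
Product: 37 (3S,6S)-6-[(1S,3aR,6S,7S,8aS)-6,7-epoxy-3a,6-dimethyl-5-oxodecahydroazulen-1-yl]-6-hydroxy-2-methylhept-1-en-3-yl acetate (target)
Conditions: Ac2O, pyridine, DMAP (5 mol %), CH2Cl2, 0 °C
Reagents that add atoms: acetic anhydride, CC(=O)OC(C)=O
Why: Nucleophile-catalysed acylation should acetylate the secondary allylic alcohol selectively, since the tertiary alcohol is far less reactive at 0 °C.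

## Compound list

1 | ethyl acetate | CCOC(C)=O | starting material
2 | methacrolein | C=C(C)C=O | starting material
3 | lithium enolate of ethyl acetate | C=C(O[Li])OCC | intermediate (not isolated)
4 | ethyl 3-hydroxy-4-methylpent-4-enoate (racemic) | CCOC(=O)CC(O)C(C)=C | intermediate
5 | ethyl (3S)-3-hydroxy-4-methylpent-4-enoate | CCOC(=O)C[C@H](O)C(C)=C | intermediate
6 | ethyl (3S)-3-[(tert-butyldimethylsilyl)oxy]-4-methylpent-4-enoate | CCOC(=O)C[C@H](O[Si](C)(C)C(C)(C)C)C(C)=C | intermediate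
7 | (3S)-3-[(tert-butyldimethylsilyl)oxy]-4-methylpent-4-en-1-ol | OCC[C@H](O[Si](C)(C)C(C)(C)C)C(C)=C | intermediate
8 | tert-butyl{[(3S)-5-iodo-2-methylpent-1-en-3-yl]oxy}dimethylsilane | ICC[C@H](O[Si](C)(C)C(C)(C)C)C(C)=C | intermediate
9 | 3-[(tert-butyldimethylsilyl)oxy]propanal | O=CCCO[Si](C)(C)C(C)(C)C | starting material
10 | 2-(triphenylphosphoranylidene)propanal | CC(C=O)=P(c1ccccc1)(c1ccccc1)c1ccccc1 | starting material
11 | (2E)-5-[(tert-butyldimethylsilyl)oxy]-2-methylpent-2-enal | O=C/C(C)=C/CCO[Si](C)(C)C(C)(C)C | intermediate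
12 | isoprene | C=CC(C)=C | starting material
13 | (1S,6R)-6-{2-[(tert-butyldimethylsilyl)oxy]ethyl}-1,4-dimethylcyclohex-3-ene-1-carbaldehyde | O=C[C@@]1(C)CC=C(C)C[C@@H]1CCO[Si](C)(C)C(C)(C)C | intermediate
14 | [(1S,6R)-6-{2-[(tert-butyldimethylsilyl)oxy]ethyl}-1,4-dimethylcyclohex-3-en-1-yl]methanol | OC[C@@]1(C)CC=C(C)C[C@@H]1CCO[Si](C)(C)C(C)(C)C | intermediate
15 | [(1S,6R)-6-{2-[(tert-butyldimethylsilyl)oxy]ethyl}-1,4-dimethylcyclohex-3-en-1-yl]methyl trifluoromethanesulfonate | O=S(=O)(OC[C@@]1(C)CC=C(C)C[C@@H]1CCO[Si](C)(C)C(C)(C)C)C(F)(F)F | intermediate (not isolated)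
16 | tert-butyl{2-[(1R,6S)-6-(bromomethyl)-3,6-dimethylcyclohex-3-en-1-yl]ethoxy}dimethylsilane | BrC[C@@]1(C)CC=C(C)C[C@@H]1CCO[Si](C)(C)C(C)(C)C | intermediate
17 | secondary ozonide (1,2,4-trioxolane) of 16 across the ring alkene, bridge configuration undefined | BrC[C@@]1(C)CC2OOC(C)(O2)C[C@@H]1CCO[Si](C)(C)C(C)(C)C | intermediate (not isolated)
18 | (3S,4S)-3-(bromomethyl)-4-{2-[(tert-butyldimethylsilyl)oxy]ethyl}-3-methyl-6-oxoheptanal | O=CC[C@](C)(CBr)[C@@H](CCO[Si](C)(C)C(C)(C)C)CC(C)=O | intermediate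
19 | 1-[(4S,5S)-4-(bromomethyl)-5-{2-[(tert-butyldimethylsilyl)oxy]ethyl}-2-hydroxy-4-methylcyclopentyl]ethan-1-one (aldol adduct, C1 and C2 undefined) | CC(=O)C1C(O)C[C@](C)(CBr)[C@H]1CCO[Si](C)(C)C(C)(C)C | intermediate (not isolated)
20 | 1-[(4S,5S)-4-(bromomethyl)-5-{2-[(tert-butyldimethylsilyl)oxy]ethyl}-4-methylcyclopent-1-en-1-yl]ethan-1-one | CC(=O)C1=CC[C@](C)(CBr)[C@H]1CCO[Si](C)(C)C(C)(C)C | intermediate
21 | 1-[(1S,2S,3S)-3-(bromomethyl)-2-{2-[(tert-butyldimethylsilyl)oxy]ethyl}-3-methylcyclopentyl]ethan-1-one (acetyl, chain and methyl all cis) | CC(=O)[C@H]1CC[C@](C)(CBr)[C@H]1CCO[Si](C)(C)C(C)(C)C | intermediate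
22 | 1-[(1S,2S,3S)-3-(bromomethyl)-2-(2-hydroxyethyl)-3-methylcyclopentyl]ethan-1-one | CC(=O)[C@H]1CC[C@](C)(CBr)[C@H]1CCO | intermediate
23 | 2-[(1S,2S,5S)-2-acetyl-5-(bromomethyl)-5-methylcyclopentyl]acetaldehyde | CC(=O)[C@H]1CC[C@](C)(CBr)[C@H]1CC=O | intermediate
24 | methyl 2-[bis(2,2,2-trifluoroethoxy)phosphoryl]propanoate | COC(=O)C(C)P(=O)(OCC(F)(F)F)OCC(F)(F)F | starting material
25 | potassium carbanion of 24 | COC(=O)[C-](C)P(=O)(OCC(F)(F)F)OCC(F)(F)F.[K+] | intermediate (not isolated)
26 | methyl (2Z)-4-[(1S,2S,5S)-2-acetyl-5-(bromomethyl)-5-methylcyclopentyl]-2-methylbut-2-enoate | CC(=O)[C@H]1CC[C@](C)(CBr)[C@H]1C/C=C(/C)C(=O)OC | intermediate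
27 | {(3S)-3-[(tert-butyldimethylsilyl)oxy]-4-methylpent-4-en-1-yl}lithium | [Li]CC[C@H](O[Si](C)(C)C(C)(C)C)C(C)=C | intermediate (not isolated)
28 | {(3S)-3-[(tert-butyldimethylsilyl)oxy]-4-methylpent-4-en-1-yl}cerium dichloride | Cl[Ce](Cl)CC[C@H](O[Si](C)(C)C(C)(C)C)C(C)=C | intermediate (not isolated)
29 | methyl (2Z)-4-[(1S,2S,5S)-5-(bromomethyl)-2-{(2S,5S)-5-[(tert-butyldimethylsilyl)oxy]-2-hydroxy-6-methylhept-6-en-2-yl}-5-methylcyclopentyl]-2-methylbut-2-enoate | C=C(C)[C@H](CC[C@](C)(O)[C@H]1CC[C@](C)(CBr)[C@H]1C/C=C(/C)C(=O)OC)O[Si](C)(C)C(C)(C)C | intermediate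
30 | (2Z)-4-[(1S,2S,5S)-5-(bromomethyl)-2-{(2S,5S)-5-[(tert-butyldimethylsilyl)oxy]-2-hydroxy-6-methylhept-6-en-2-yl}-5-methylcyclopentyl]-2-methylbut-2-enoic acid | C=C(C)[C@H](CC[C@](C)(O)[C@H]1CC[C@](C)(CBr)[C@H]1C/C=C(/C)C(=O)O)O[Si](C)(C)C(C)(C)C | intermediate
31 | S-pyridin-2-yl thioester of 30 | C=C(C)[C@H](CC[C@](C)(O)[C@H]1CC[C@](C)(CBr)[C@H]1C/C=C(/C)C(=O)Sc1ccccn1)O[Si](C)(C)C(C)(C)C | intermediate
32 | (1S,3aR,8aS)-1-{(2S,5S)-5-[(tert-butyldimethylsilyl)oxy]-2-hydroxy-6-methylhept-6-en-2-yl}-3a,6-dimethyl-2,3,3a,4,8,8a-hexahydroazulen-5(1H)-one (trans-fused) | C=C(C)[C@H](CC[C@](C)(O)[C@H]1CC[C@]2(C)CC(=O)C(C)=CC[C@@H]12)O[Si](C)(C)C(C)(C)C | intermediate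
33 | (1S,3aR,5R,8aS)-allylic alcohol of 32 (5-OH cis to 3a-CH3) | C=C(C)[C@H](CC[C@](C)(O)[C@H]1CC[C@]2(C)C[C@@H](O)C(C)=CC[C@@H]12)O[Si](C)(C)C(C)(C)C | intermediate
34 | (1S,3aR,5R,6R,7S,8aS)-6,7-epoxy alcohol (oxirane cis to 5-OH and 3a-CH3) | C=C(C)[C@H](CC[C@](C)(O)[C@H]1CC[C@]2(C)C[C@@H](O)[C@@]3(C)O[C@H]3C[C@@H]12)O[Si](C)(C)C(C)(C)C | intermediate
35 | (1S,3aR,6S,7S,8aS)-1-{(2S,5S)-5-[(tert-butyldimethylsilyl)oxy]-2-hydroxy-6-methylhept-6-en-2-yl}-6,7-epoxy-3a,6-dimethyloctahydroazulen-5(1H)-one | C=C(C)[C@H](CC[C@](C)(O)[C@H]1CC[C@]2(C)CC(=O)[C@@]3(C)O[C@H]3C[C@@H]12)O[Si](C)(C)C(C)(C)C | intermediate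
36 | (1S,3aR,6S,7S,8aS)-1-[(2S,5S)-2,5-dihydroxy-6-methylhept-6-en-2-yl]-6,7-epoxy-3a,6-dimethyloctahydroazulen-5(1H)-one | C=C(C)[C@H](CC[C@](C)(O)[C@H]1CC[C@]2(C)CC(=O)[C@@]3(C)O[C@H]3C[C@@H]12)O | intermediate
37 | (3S,6S)-6-[(1S,3aR,6S,7S,8aS)-6,7-epoxy-3a,6-dimethyl-5-oxodecahydroazulen-1-yl]-6-hydroxy-2-methylhept-1-en-3-yl acetate | C=C(C)[C@H](CC[C@](C)(O)[C@H]1CC[C@]2(C)CC(=O)[C@@]3(C)O[C@H]3C[C@@H]12)OC(C)=O | target

## Step count and risks

Total step count: 24. Longest linear sequence: 19 steps (steps 6–24, from 9 and 10); the side-chain branch (steps 1–5) joins at step 16.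

Steps most likely to fail:

1. Step 19 (proposed new method). The neopentyl radical may be reduced or may couple between molecules before it meets its own acylnickel, and the Z-enoyl unit may isomerise under thiolate or nickel hydride, which stops ring closure. The fallback replaces the radical cross-electrophile union by a polar coupling of a preformed carbon nucleophile. It sets out from acid 30, which is converted (EtSH, EDC·HCl, DMAP, CH2Cl2) into the S-ethyl thioester F1. Zinc insertion into the C–Br bond (Zn dust, LiCl, THF, 50 °C) would give the neopentylzinc bromide F2. F2 is closed by an intramolecular Fukuyama coupling (PdCl2(PPh3)2, toluene/THF, 23 → 50 °C, high dilution), and the sequence comes back to the route at enone 32.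

2. Step 16. The face selectivity at the acetyl carbonyl may be low or opposite to the Felkin–Anh prediction, and partial enolisation would epimerise the cis-acetyl centre. The fallback introduces the two carbinol substituents in the inverse order, so that the same facial preference gives the (2S) carbinol. It sets out from ketone 21. Haloform cleavage (NaOBr, dioxane/H2O, 0 °C) gives the cyclopentanecarboxylic acid F3. Amidation (MeNHOMe·HCl, EDC·HCl, i-Pr2NEt) gives the Weinreb amide F4. Addition of organolithium 27 gives the chain ketone F5, and MeMgBr/CeCl3 (THF, −78 °C) gives the tertiary alcohol F6. Selective cleavage of the primary silyl ether (HF·pyridine, pyridine, 0 °C) gives the diol F7. Oxidation (TEMPO, PhI(OAc)2) gives the hydroxy aldehyde F8, which is expected to exist as its lactol. Still–Gennari olefination of F8 with 25 (extra base to open the lactol) comes back to the route at 29.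

3. Step 7. The trisubstituted enal may react too slowly with isoprene at the temperatures needed for good enantiofacial discrimination, which would give low conversion or low enantiomeric purity. The fallback replaces asymmetric catalysis by a racemic cycloaddition and covalent resolution. It sets out from 11 and 12: EtAlCl2 (CH2Cl2, −78 → 0 °C) would give 13 together with its enantiomer F9. NaBH4 then gives 14 together with its enantiomer F10. Esterification with (S)-O-acetylmandelic acid (DCC, DMAP) gives the diastereomeric esters F11 (from 14) and F12 (from F10), which are separated by chromatography or crystallisation. Methanolysis of F11 (K2CO3, MeOH) comes back to the route at alcohol 14.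

Further compounds

F1 | step 19 | S-ethyl (2Z)-4-[(1S,2S,5S)-5-(bromomethyl)-2-{(2S,5S)-5-[(tert-butyldimethylsilyl)oxy]-2-hydroxy-6-methylhept-6-en-2-yl}-5-methylcyclopentyl]-2-methylbut-2-enethioate | C=C(C)[C@H](CC[C@](C)(O)[C@H]1CC[C@](C)(CBr)[C@H]1C/C=C(/C)C(=O)SCC)O[Si](C)(C)C(C)(C)C
F2 | step 19 | neopentylzinc bromide derived from F1 | C=C(C)[C@H](CC[C@](C)(O)[C@H]1CC[C@](C)(C[Zn]Br)[C@H]1C/C=C(/C)C(=O)SCC)O[Si](C)(C)C(C)(C)C
F3 | step 16 | (1S,2S,3S)-3-(bromomethyl)-2-{2-[(tert-butyldimethylsilyl)oxy]ethyl}-3-methylcyclopentane-1-carboxylic acid | OC(=O)[C@H]1CC[C@](C)(CBr)[C@H]1CCO[Si](C)(C)C(C)(C)C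
F4 | step 16 | N-methoxy-N-methyl amide of F3 | CON(C)C(=O)[C@H]1CC[C@](C)(CBr)[C@H]1CCO[Si](C)(C)C(C)(C)C
F5 | step 16 | (4S)-1-[(1S,2S,3S)-3-(bromomethyl)-2-{2-[(tert-butyldimethylsilyl)oxy]ethyl}-3-methylcyclopentyl]-4-[(tert-butyldimethylsilyl)oxy]-5-methylhex-5-en-1-one | C=C(C)[C@H](CCC(=O)[C@H]1CC[C@](C)(CBr)[C@H]1CCO[Si](C)(C)C(C)(C)C)O[Si](C)(C)C(C)(C)C
F6 | step 16 | (2S,5S)-2-[(1S,2S,3S)-3-(bromomethyl)-2-{2-[(tert-butyldimethylsilyl)oxy]ethyl}-3-methylcyclopentyl]-5-[(tert-butyldimethylsilyl)oxy]-6-methylhept-6-en-2-ol | C=C(C)[C@H](CC[C@](C)(O)[C@H]1CC[C@](C)(CBr)[C@H]1CCO[Si](C)(C)C(C)(C)C)O[Si](C)(C)C(C)(C)C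
F7 | step 16 | (2S,5S)-2-[(1S,2S,3S)-3-(bromomethyl)-2-(2-hydroxyethyl)-3-methylcyclopentyl]-5-[(tert-butyldimethylsilyl)oxy]-6-methylhept-6-en-2-ol | C=C(C)[C@H](CC[C@](C)(O)[C@H]1CC[C@](C)(CBr)[C@H]1CCO)O[Si](C)(C)C(C)(C)C
F8 | step 16 | 2-[(1S,2S,5S)-5-(bromomethyl)-2-{(2S,5S)-5-[(tert-butyldimethylsilyl)oxy]-2-hydroxy-6-methylhept-6-en-2-yl}-5-methylcyclopentyl]acetaldehyde (open form of the lactol) | C=C(C)[C@H](CC[C@](C)(O)[C@H]1CC[C@](C)(CBr)[C@H]1CC=O)O[Si](C)(C)C(C)(C)C
F9 | step 7 | (1R,6S)-6-{2-[(tert-butyldimethylsilyl)oxy]ethyl}-1,4-dimethylcyclohex-3-ene-1-carbaldehyde (enantiomer of 13) | O=C[C@]1(C)CC=C(C)C[C@H]1CCO[Si](C)(C)C(C)(C)C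
F10 | step 7 | [(1R,6S)-6-{2-[(tert-butyldimethylsilyl)oxy]ethyl}-1,4-dimethylcyclohex-3-en-1-yl]methanol (enantiomer of 14) | OC[C@]1(C)CC=C(C)C[C@H]1CCO[Si](C)(C)C(C)(C)C
F11 | step 7 | (S)-O-acetylmandelate ester of 14 | CC(=O)O[C@@H](c1ccccc1)C(=O)OC[C@@]1(C)CC=C(C)C[C@@H]1CCO[Si](C)(C)C(C)(C)C
F12 | step 7 | (S)-O-acetylmandelate ester of F10 | CC(=O)O[C@@H](c1ccccc1)C(=O)OC[C@]1(C)CC=C(C)C[C@H]1CCO[Si](C)(C)C(C)(C)C
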